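# Proposed total synthesis of CNP0319766.1 through palladium-catalysed cyclocarbonylation of an ethynyl carbinol

## Analysis of the target

The target is a cembranoid: a 14-membered carbocycle, numbered here C1 (the carbon carrying the exocyclic methylene) to C14 (the carbon carrying OOH) in the direction of the epoxide. A six-membered lactone bridges ring carbons C8 and C10 (oxan-2-one numbering: O1, C2 carbonyl, C3 bearing the methyl, C4 = ring C8, C5 = ring C9, C6 = ring C10). There are seven stereocentres: the trans-epoxide C4/C5 (4S,5S, the oxide of an E-trisubstituted alkene), lactone C3 (S), ring C8 (R) and C10 (R), the tertiary carbinol C11 (S) next to the lactone C–O carbon, and the hydroperoxide carbon C14 (R) next to the 1,1-disubstituted alkene at C1. In the lactone the C3 methyl is trans to the ring bond at C8, and the ring bonds at C8 and C10 are cis, so all three substituents can be equatorial and the C3 configuration is the thermodynamic one. The epoxide and C14 are remote from the lactone cluster and cannot be set by relay from it. The sensitive groups are the secondary allylic hydroperoxide (phosphines, sulfides, low-valent metals, strong base), the trisubstituted epoxide (acid, transannular opening), the lactone with its epimerisable C3 (hydroxide, alkoxide), and the tertiary hydroxyl, which sits 1,4 to C14 and would close a tetrahydrofuran if C14 carried a leaving group. The synthesis is hard because a 14-membered ring must be closed with three separated stereochemical clusters in place, and because the O–O bond has to arrive last under conditions that spare epoxide and lactone. The strategy rests on the C2(=O)–C3(H)CH3 unit of the lactone: together with O1 it equals an ethynyl group on ring C8, one carbon from carbon monoxide and the hydroxyl on ring C10.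

## Retrosynthetic reasoning

**C14–O bond.** The target 44 is unmasked from peroxy ketal 43, and 43 is cut at the C14–O bond into the (14S)-allylic alcohol 38 and the acetone-derived hydroperoxide 40 (made from alkene 39). Cutting here puts the O–O bond into the last two steps, so no earlier reagent has to tolerate it. The forward reaction is an invertive displacement, which ties the C14 configuration to an alcohol that can be set by a reagent. The tertiary oxygen stays silylated through this step so that it cannot close a tetrahydrofuran onto C14.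

**C14 configuration and the C1–C14 bond.** Alcohol 38 comes from enone 37 by catalyst-controlled reduction, and 37 from alcohols 36 and silyl ethers 35. Ring 35 is opened at the C1–C14 bond to ynal 34. This bond joins the methylene-bearing sp2 carbon to the carbinol carbon, so one reductive alkyne–aldehyde coupling creates ring, methylene and oxygen function together from two inert chain termini. The forward closure must bond the aldehyde to the internal alkyne carbon (14-ring, exocyclic alkene) and not to the terminal one (15-ring). The configuration at C14 is not entrusted to the ring closure; it is erased in 37 and reset.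

**Epoxide C–O bonds.** Aldehyde 34 goes back through alcohol 33 to PMB ether 32, and the epoxide of 32 is removed to give E-alkene 31. The epoxidation is placed in the open chain because there the chiral dioxirane alone decides the face, whereas in the macrocycle ring conformation would compete.

**C5–C6 bond.** Alkene 31 (via its silyl-protected form 30) is cut between the methyl-bearing alkene carbon and the arm CH2 into alkyl iodide 21 and vinyl iodide 28. The E-geometry of the trisubstituted alkene is then made in a small fragment (28 from hexynol 22 by syn-hydrometalation) and only has to be retained in an sp3–sp2 coupling. Cutting inside the alkene instead would require an E-selective trisubstituted olefination on the full lactone.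

**C3 methyl.** Iodide 21 comes from alcohol 20 and silyl ether 19, and 19 from the methylene lactone 17 by adding hydrogen across the exocyclic alkene. Because the required C3 epimer is the more stable one, the forward step need not be face-selective; equilibration through the enolate corrects it.

**Lactone C2–C3 and C2–O1 bonds (key disconnection).** Lactone 17 is cut at both bonds to its carbonyl carbon, which leaves the ethynyl carbinol 16. This removes the lactone ring and its one-carbon carbonyl in a single move and reduces the lactone to an alkyne and an alcohol in a 1,5-relationship. An acylation-based alternative (ester of the C10 hydroxyl, then C3–C4 bond formation) would have to create ring C8 during ring closure; here C8 and C10 are fixed beforehand. The forward reaction must be Markovnikov and must find only one free hydroxyl.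

**C8–alkynyl bond and the C10 carbinol.** Alkynol 16 comes from its silylalkyne 14, 14 from ketone 13 by reagent-controlled reduction (C10), and 13 from enone 11 and silylacetylene 12 by asymmetric conjugate alkynylation (C8). The β-carbon of an E-enone is the natural place to introduce an ethynyl group enantioselectively, and the ketone then serves as the handle for C10.

**C9–C10 bond and C11.** Enone 11 arises from allylic alcohol 10, cut at C9–C10 into aldehyde 6 and alkyne 7. Aldehyde 6 goes back through 5, 4 and 2 to (S)-linalool 1, whose carbinol carbon becomes C11. The two alkenes of 1 are cleaved in turn, the trisubstituted one to give the C12–C14 arm and the vinyl group to give C10.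

## Alternatives that were turned down

**Alternative 1: double asymmetric epoxidation with lactonising epoxide opening.** The disconnection removes both epoxides and the lactone C–O bond at once and leads to the 14-membered diene acid A1. In the forward key step both E-trisubstituted alkenes of A1 are epoxidised with whichever enantiomer of the fructose-derived dioxirane catalyst delivers the 4S,5S configuration, and the carboxylate opens the nearer epoxide at its CH carbon to give epoxy hydroxy lactone A2.
- For it: it forms two rings, four stereocentres and the tertiary alcohol in one operation, and it follows the probable biogenesis. On step economy at the late stage it is stronger than the chosen route.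
- Against it: the whole difficulty moves into A1, a macrocycle that already needs three stereocentres. Two macrocyclic alkenes must both obey the catalyst against the ring's own facial bias, and a mismatch at either gives a diastereomer that is hard to separate. The carboxylate has to attack the CH carbon (six-membered ring) although acid activation favours the tertiary carbon (seven-membered ring), and the second epoxide must survive that activation.
- Comparison: the chosen strategy gives this brevity up. In return, each stereocentre is set in an acyclic or small-ring setting by one reagent, and the lactone can only form at one oxygen.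

**Alternative 2: Tsuji–Trost macrocyclisation through a 2-substituted allyl unit.** The ring is cut between the two CH2 carbons on the epoxide side (C2–C3). The acyclic precursor A3 carries an allylic methyl carbonate next to C1 and an allylic phenyl sulfone at the other chain end. Pd(PPh3)4 ionises the carbonate and the sulfonyl carbanion closes the ring to macrocyclic sulfone A4.
- For it: the allyl unit has two equivalent CH2 termini, so there is no regiochemical question. Allylic alkylation is a proven way to 14-membered carbocycles. C14 is set in the open chain before ring closure, which is a real advantage over the chosen route, where C14 has to be corrected after macrocyclisation.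
- Against it: the sulfonyl carbanion is generated next to an epimerisable lactone, and the silyloxy group at C14 is allylic to the same π-allyl unit and invites elimination. After closure the sulfone must be removed reductively from an allylic position, which can move or isomerise the C4=C5 alkene. The epoxidation then has to be done on the macrocycle, with the facial problem noted above.
- Comparison: Alternative 2 says nothing about how the lactone is made and would still need chemistry like that of the chosen key step. The chosen strategy spends its key step on the lactone and keeps the epoxidation acyclic.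

**Alternative 3: radical macrocyclisation onto the unsaturated lactone.** The ring is cut at C7–C8. The primary iodide A5 is converted with (Me3Si)3SiH and a radical initiator into a radical that adds to C4 of the 5,6-dihydropyran-2-one, giving macrocycle A6 without the C3 methyl.
- For it: the conditions are neutral and tolerate epoxide, silyl ethers and the exocyclic alkene. The acceptor is polarity-matched. C14 and the epoxide are set beforehand, and the unsaturated lactone is easy to make.
- Against it: the new stereocentre at ring C8 is created in the macrocyclisation and depends on the transition-state conformation of a 14-membered ring. The 4,6-cis outcome is plausible but not enforced by any reagent. Premature reduction of the radical competes at the dilution needed. The C3 methyl must then be added by enolate alkylation on the macrocycle.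
- Comparison: Alternative 3 is the most convergent of the three and is as strong as the chosen route for C14. The chosen strategy sets ring C8 by a chiral catalyst before any ring exists and obtains C3 by thermodynamic control, so no lactone stereocentre depends on macrocycle conformation.

Key step: step 10

Assumptions:
- (S)-(+)-Linalool of high enantiomeric purity is taken as commercially available; C11 inherits its purity, so the lot is to be checked.
- The sense of the rhodium ligand in step 7 is assigned from the accepted quadrant model for rhodium/biaryl-bisphosphine 1,4-additions, in which the (S)-ligand delivers the carbon group to the α-si face of an (E)-enone.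
- Chain intermediates are named as nonanes or oxan-2-ones; "ring C" numbers refer to the macrocycle numbering defined above.

## Route

Step 1
Reactants: 1 (S)-linalool
Product: 2 (S)-linalool triethylsilyl ether
Conditions: Et3SiOTf, 2,6-lutidine, CH2Cl2, −78 → 0 °C
Reagents that add atoms: triethylsilyl trifluoromethanesulfonate, CC[Si](CC)(CC)OS(=O)(=O)C(F)(F)F
Why: Silyl triflate with lutidine silylates the hindered tertiary hydroxyl without ionising the allylic carbinol (silyl ether formation); the carbinol carbon, future ring C11, is not touched.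

Step 2
Reactants: 2 (S)-linalool triethylsilyl ether
Product: 4 (4S)-4-methyl-4-(triethylsilyloxy)hex-5-en-1-ol, via ozonide 3 (not isolated)
Conditions: O3 (1.0 equiv), CH2Cl2, −78 °C; then NaBH4, MeOH, −78 °C → rt
Reagents that add atoms: ozone, [O-][O+]=O
Why: Ozone reacts much faster with the electron-rich trisubstituted alkene than with the vinyl group next to the quaternary silyloxy carbon, so one equivalent should cleave only the isopropylidene end (chemoselective ozonolysis); hydride reduction of the ozonide gives the primary alcohol that becomes C14–O.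

Step 3
Reactants: 4 (4S)-4-methyl-4-(triethylsilyloxy)hex-5-en-1-ol
Product: 5 (4S)-1-(4-methoxybenzyloxy)-4-methyl-4-(triethylsilyloxy)hex-5-ene
Conditions: NaH, 4-methoxybenzyl chloride, Bu4NI (cat.), DMF, 0 °C → rt
Reagents that add atoms: 4-methoxybenzyl chloride, COc1ccc(CCl)cc1
Why: Williamson etherification of the only free hydroxyl; the PMB ether is orthogonal to the two silyl ethers used later and is removed oxidatively just before the ring closure.

Step 4
Reactants: 5 (4S)-1-(4-methoxybenzyloxy)-4-methyl-4-(triethylsilyloxy)hex-5-ene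
Product: 6 (2S)-5-(4-methoxybenzyloxy)-2-methyl-2-(triethylsilyloxy)pentanal
Conditions: OsO4 (2 mol%), NaIO4, 2,6-lutidine, dioxane–H2O (3:1), rt
Reagents that add atoms: sodium periodate (terminal oxidant, oxygen delivered through catalytic OsO4), [Na+].[O-]I(=O)(=O)=O
Why: Lemieux–Johnson cleavage of the remaining vinyl group avoids ozone in the presence of the PMB arene; the aldehyde has no α-hydrogen and cannot epimerise.

Step 5
Reactants: 7 tert-butyl(but-3-yn-1-yloxy)dimethylsilane, 6 (2S)-5-(4-methoxybenzyloxy)-2-methyl-2-(triethylsilyloxy)pentanal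
Product: 10 (3E,6S)-1-(tert-butyldimethylsilyloxy)-9-(4-methoxybenzyloxy)-6-methyl-6-(triethylsilyloxy)non-3-en-5-ol (both C5 epimers), via alkenylzirconocene chloride 8 (not isolated), via alkenyl(methyl)zinc 9 (not isolated)
Conditions: 7, Cp2Zr(H)Cl, CH2Cl2, rt; Me2Zn, −65 °C; then 6, 0 °C
Reagents that add atoms: none
Why: syn-Hydrozirconation of the terminal alkyne fixes the E-geometry, and zirconium-to-zinc transmetalation gives an alkenylzinc that adds to the hindered aldehyde (hydrozirconation–transmetalation–carbonyl addition); the new carbinol centre is left uncontrolled because it is oxidised in the next step.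

Step 6
Reactants: 10 (3E,6S)-1-(tert-butyldimethylsilyloxy)-9-(4-methoxybenzyloxy)-6-methyl-6-(triethylsilyloxy)non-3-en-5-ol
Product: 11 (3E,6S)-1-(tert-butyldimethylsilyloxy)-9-(4-methoxybenzyloxy)-6-methyl-6-(triethylsilyloxy)non-3-en-5-one
Conditions: DMP, NaHCO3, CH2Cl2, 0 °C → rt
Reagents that add atoms: none
Why: Dess–Martin oxidation of the allylic alcohol gives the E-enone under buffered conditions that keep both silyl ethers and the alkene geometry.

Step 7
Reactants: 11 (3E,6S)-1-(tert-butyldimethylsilyloxy)-9-(4-methoxybenzyloxy)-6-methyl-6-(triethylsilyloxy)non-3-en-5-one, 12 ethynyltriisopropylsilane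
Product: 13 (3R,6S)-1-(tert-butyldimethylsilyloxy)-9-(4-methoxybenzyloxy)-6-methyl-6-(triethylsilyloxy)-3-[(triisopropylsilyl)ethynyl]nonan-5-one
Conditions: [Rh(OAc)(C2H4)2]2 (2.5 mol%), (S)-DTBM-SEGPHOS [(S)-5,5′-bis{bis(3,5-di-tert-butyl-4-methoxyphenyl)phosphino}-4,4′-bi-1,3-benzodioxole] (5.5 mol%), 12 (2 equiv), 1,4-dioxane, 80 °C
Reagents that add atoms: none
Why: Rhodium-catalysed asymmetric conjugate alkynylation of a linear enone; the bulky silyl group and the bulky bisphosphine suppress alkyne dimerisation, and the (S)-ligand should deliver the alkynyl group to the α-si face, giving the (3R) centre (ring C8) under catalyst control because the only existing stereocentre is remote and on the other side of the carbonyl.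

Step 8
Reactants: 13 (3R,6S)-1-(tert-butyldimethylsilyloxy)-9-(4-methoxybenzyloxy)-6-methyl-6-(triethylsilyloxy)-3-[(triisopropylsilyl)ethynyl]nonan-5-one
Product: 14 (3R,5R,6S)-1-(tert-butyldimethylsilyloxy)-9-(4-methoxybenzyloxy)-6-methyl-6-(triethylsilyloxy)-3-[(triisopropylsilyl)ethynyl]nonan-5-ol
Conditions: (S)-2-methyl-CBS-oxazaborolidine [(S)-1-methyl-3,3-diphenyltetrahydro-1H,3H-pyrrolo[1,2-c][1,3,2]oxazaborole] (0.3 equiv), BH3·SMe2, THF, −30 °C; MeOH quench
Reagents that add atoms: none
Why: Corey–Bakshi–Shibata reduction; the quaternary silyloxy carbon is the large ketone substituent and the CH2 the small one, so the (S)-catalyst should give the (5R) carbinol (ring C10), while substrate bias is weak because the quaternary α-carbon carries methyl and CH2 groups of similar size; the bulky silyl group shields the alkyne from borane.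

Step 9
Reactants: 14 (3R,5R,6S)-1-(tert-butyldimethylsilyloxy)-9-(4-methoxybenzyloxy)-6-methyl-6-(triethylsilyloxy)-3-[(triisopropylsilyl)ethynyl]nonan-5-ol
Product: 16 (3R,5R,6S)-1-(tert-butyldimethylsilyloxy)-3-ethynyl-9-(4-methoxybenzyloxy)-6-methyl-6-(triethylsilyloxy)nonan-5-ol, via silver acetylide 15 (not isolated)
Conditions: AgF (1.5 equiv), MeOH, rt, dark; then 1 M HCl (aq), 0 °C, brief
Reagents that add atoms: none
Why: AgF cleaves the alkynyl–silicon bond through the silver acetylide under nearly neutral conditions that leave the alkyl silyl ethers in place and should not trigger a 1,2-silyl shift to the new hydroxyl (silver-mediated protodesilylation of a bulky silylalkyne); brief acid liberates the terminal alkyne.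

Step 10
Reactants: 16 (3R,5R,6S)-1-(tert-butyldimethylsilyloxy)-3-ethynyl-9-(4-methoxybenzyloxy)-6-methyl-6-(triethylsilyloxy)nonan-5-ol
Product: 17 (4R,6R)-4-[2-(tert-butyldimethylsilyloxy)ethyl]-6-[(2S)-5-(4-methoxybenzyloxy)-2-(triethylsilyloxy)pentan-2-yl]-3-methylideneoxan-2-one
Conditions: Pd(OAc)2 (3 mol%), 2-(diphenylphosphino)pyridine (30 mol%), TsOH·H2O (15 mol%), CO (20 bar), toluene, 50 °C
Reagents that add atoms: carbon monoxide, [C-]#[O+]
Why: Under CO the acid-activated Pd(OAc)2/2-(diphenylphosphino)pyridine system forms a cationic hydride of divalent palladium that adds across the terminal alkyne with palladium on the internal carbon; CO insertion gives an α-substituted acryloyl–palladium species, which the C5 hydroxyl (ring C10–O) captures to release the lactone and return the hydride. The closest known reaction type is the Markovnikov alkoxycarbonylation of 1-alkynes and its intramolecular form, the cyclocarbonylation of but-3-yn-1-ols and pent-4-yn-1-ols to α-methylene γ- and δ-lactones. The ring closes by a 6-exo-trig acyl substitution; the internal alkyne carbon becomes lactone C3, the terminal carbon the exocyclic methylene, and the C2–C3 and C2–O1 bonds are the two skeletal bonds formed. No stereocentre is created, and lactone C4 and C6, fixed in steps 7 and 8, are not epimerisable under these conditions. The step needs branched regioselectivity, which the P,N-ligand provides by acting as a proton relay at palladium. It also needs a single oxygen nucleophile, which the substrate secures because the tertiary oxygen and both primary oxygens are masked. The sulfonic acid is kept below the ligand loading so that the pyridyl nitrogen buffers the medium and the silyl and PMB ethers should survive.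

Step 11
Reactants: 17 (4R,6R)-4-[2-(tert-butyldimethylsilyloxy)ethyl]-6-[(2S)-5-(4-methoxybenzyloxy)-2-(triethylsilyloxy)pentan-2-yl]-3-methylideneoxan-2-one
Product: 19 (3S,4R,6R)-4-[2-(tert-butyldimethylsilyloxy)ethyl]-3-methyl-6-[(2S)-5-(4-methoxybenzyloxy)-2-(triethylsilyloxy)pentan-2-yl]oxan-2-one, via 3-epi lactone 18 (not isolated)
Conditions: H2 (1 atm), RhCl(PPh3)3 (5 mol%), toluene, rt; then KOtBu (0.2 equiv), tBuOH–THF, 0 °C → rt
Reagents that add atoms: none
Why: Homogeneous hydrogenation reduces the unhindered 1,1-disubstituted conjugated alkene without touching the PMB ether; whatever C3 mixture forms is equilibrated through the lactone enolate to the 3,4-trans isomer, in which methyl, arm and side chain are all equatorial (thermodynamic control of C3).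

Step 12
Reactants: 19 (3S,4R,6R)-4-[2-(tert-butyldimethylsilyloxy)ethyl]-3-methyl-6-[(2S)-5-(4-methoxybenzyloxy)-2-(triethylsilyloxy)pentan-2-yl]oxan-2-one
Product: 20 (3S,4R,6R)-4-(2-hydroxyethyl)-3-methyl-6-[(2S)-5-(4-methoxybenzyloxy)-2-(triethylsilyloxy)pentan-2-yl]oxan-2-one
Conditions: HF·pyridine, pyridine, THF, 0 °C
Reagents that add atoms: none
Why: Buffered HF·pyridine removes the unhindered primary tert-butyldimethylsilyl ether much faster than the tertiary triethylsilyl ether, which is flanked by a fully substituted carbon (selective desilylation).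

Step 13
Reactants: 20 (3S,4R,6R)-4-(2-hydroxyethyl)-3-methyl-6-[(2S)-5-(4-methoxybenzyloxy)-2-(triethylsilyloxy)pentan-2-yl]oxan-2-one
Product: 21 (3S,4S,6R)-4-(2-iodoethyl)-3-methyl-6-[(2S)-5-(4-methoxybenzyloxy)-2-(triethylsilyloxy)pentan-2-yl]oxan-2-one (same spatial arrangement as 20; the C4 descriptor changes through the priority of iodine)
Conditions: I2, PPh3, imidazole, CH2Cl2, 0 °C → rt
Reagents that add atoms: iodine, II
Why: Appel-type iodination of the primary alcohol under neutral conditions that leave lactone, silyl ether and PMB ether intact.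

Step 14
Reactants: 22 hex-4-yn-1-ol
Product: 24 (E)-5-iodohex-4-en-1-ol, via alkenylzirconocene 23 (not isolated)
Conditions: Cp2Zr(H)Cl (2.5 equiv), THF, 50 °C; then I2, 0 °C
Reagents that add atoms: iodine, II
Why: Hydrozirconation of the 2-alkyne with excess reagent equilibrates to zirconium on the less hindered, methyl-bearing carbon, and iodinolysis with retention gives the (E)-2-iodo-2-alkene; the syn-addition fixes the geometry of the future C4=C5 alkene.

Step 15
Reactants: 24 (E)-5-iodohex-4-en-1-ol
Product: 25 (E)-5-iodohex-4-enal
Conditions: DMP, NaHCO3, CH2Cl2, 0 °C → rt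
Reagents that add atoms: none
Why: Dess–Martin oxidation of a primary alcohol; the vinyl iodide is inert.

Step 16
Reactants: 25 (E)-5-iodohex-4-enal
Product: 26 (E)-6-iodohept-5-en-1-yne
Conditions: dimethyl (1-diazo-2-oxopropyl)phosphonate, K2CO3, MeOH, 0 °C → rt
Reagents that add atoms: dimethyl (1-diazo-2-oxopropyl)phosphonate, COP(=O)(OC)C(=[N+]=[N-])C(C)=O
Why: Ohira–Bestmann homologation turns the aldehyde into the terminal alkyne (future ring C1 and its methylene carbon) without base strong enough to affect the vinyl iodide.

Step 17
Reactants: 26 (E)-6-iodohept-5-en-1-yne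
Product: 28 (E)-(6-iodohept-5-en-1-yn-1-yl)trimethylsilane, via lithium acetylide 27 (not isolated)
Conditions: LiN(SiMe3)2, THF, −78 °C; Me3SiCl, −78 °C → rt
Reagents that add atoms: chlorotrimethylsilane, C[Si](C)(C)Cl
Why: Deprotonation and C-silylation mask the acidic alkyne C–H so that it cannot quench the alkylzinc or enter palladium chemistry in step 18; the amide base does not exchange the vinyl iodide.

Step 18
Reactants: 21 (3S,4S,6R)-4-(2-iodoethyl)-3-methyl-6-[(2S)-5-(4-methoxybenzyloxy)-2-(triethylsilyloxy)pentan-2-yl]oxan-2-one, 28 (E)-(6-iodohept-5-en-1-yn-1-yl)trimethylsilane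
Product: 30 (3S,4R,6R)-3-methyl-4-[(3E)-3-methyl-8-(trimethylsilyl)oct-3-en-7-yn-1-yl]-6-[(2S)-5-(4-methoxybenzyloxy)-2-(triethylsilyloxy)pentan-2-yl]oxan-2-one, via alkylzinc iodide 29 (not isolated)
Conditions: 21, Zn (activated with 1,2-dibromoethane and Me3SiCl), LiCl, THF, 40 °C; then 28, Pd(PPh3)4 (5 mol%), THF, rt → 45 °C
Reagents that add atoms: none
Why: Zinc insertion into the primary iodide tolerates the lactone and the ethers, and the Negishi sp3–sp2 coupling forms the C5–C6 bond with retention of the alkene geometry, so the E-configuration made in step 14 is carried into the chain.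

Step 19
Reactants: 30 (3S,4R,6R)-3-methyl-4-[(3E)-3-methyl-8-(trimethylsilyl)oct-3-en-7-yn-1-yl]-6-[(2S)-5-(4-methoxybenzyloxy)-2-(triethylsilyloxy)pentan-2-yl]oxan-2-one
Product: 31 (3S,4R,6R)-3-methyl-4-[(3E)-3-methyloct-3-en-7-yn-1-yl]-6-[(2S)-5-(4-methoxybenzyloxy)-2-(triethylsilyloxy)pentan-2-yl]oxan-2-one
Conditions: AgNO3 (0.2 equiv), CH2Cl2–MeOH–H2O (7:4:1), rt
Reagents that add atoms: none
Why: Silver-catalysed protodesilylation removes the alkynyl trimethylsilyl group at neutral pH, which avoids the methoxide or fluoride conditions that would endanger the lactone or the tertiary silyl ether.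

Step 20
Reactants: 31 (3S,4R,6R)-3-methyl-4-[(3E)-3-methyloct-3-en-7-yn-1-yl]-6-[(2S)-5-(4-methoxybenzyloxy)-2-(triethylsilyloxy)pentan-2-yl]oxan-2-one
Product: 32 (3S,4R,6R)-4-{2-[(2S,3S)-3-(but-3-yn-1-yl)-2-methyloxiran-2-yl]ethyl}-3-methyl-6-[(2S)-5-(4-methoxybenzyloxy)-2-(triethylsilyloxy)pentan-2-yl]oxan-2-one
Conditions: 1,2:4,5-di-O-isopropylidene-β-L-erythro-2,3-hexodiulo-2,6-pyranose (0.5 equiv), KHSO5 (as 2KHSO5·KHSO4·K2SO4), K2CO3, Bu4NHSO4, Na2B4O7 buffer with Na2EDTA, MeCN–CH2(OMe)2, −5 → 0 °C, short reaction time
Reagents that add atoms: potassium peroxymonosulfate, [K+].[O-]S(=O)(=O)OO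
Why: Shi epoxidation; the dioxirane of the L-configured ketone (the enantiomer of the D-fructose-derived catalyst) attacks the E-trisubstituted alkene through the spiro transition state to give the (S,S)-epoxide (ring C4, C5) under reagent control in an open chain, while the terminal alkyne is inert and the hindered lactone should survive the short exposure to the basic buffer.

Step 21
Reactants: 32 (3S,4R,6R)-4-{2-[(2S,3S)-3-(but-3-yn-1-yl)-2-methyloxiran-2-yl]ethyl}-3-methyl-6-[(2S)-5-(4-methoxybenzyloxy)-2-(triethylsilyloxy)pentan-2-yl]oxan-2-one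
Product: 33 (3S,4R,6R)-4-{2-[(2S,3S)-3-(but-3-yn-1-yl)-2-methyloxiran-2-yl]ethyl}-6-[(2S)-5-hydroxy-2-(triethylsilyloxy)pentan-2-yl]-3-methyloxan-2-one
Conditions: DDQ, CH2Cl2–pH 7 phosphate buffer (10:1), 0 °C
Reagents that add atoms: none
Why: Oxidative cleavage of the PMB ether under buffered conditions leaves epoxide, alkyne, lactone and tertiary silyl ether untouched.

Step 22
Reactants: 33 (3S,4R,6R)-4-{2-[(2S,3S)-3-(but-3-yn-1-yl)-2-methyloxiran-2-yl]ethyl}-6-[(2S)-5-hydroxy-2-(triethylsilyloxy)pentan-2-yl]-3-methyloxan-2-one
Product: 34 (4S)-4-[(2R,4R,5S)-4-{2-[(2S,3S)-3-(but-3-yn-1-yl)-2-methyloxiran-2-yl]ethyl}-5-methyl-6-oxooxan-2-yl]-4-(triethylsilyloxy)pentanal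
Conditions: DMP, NaHCO3, CH2Cl2, 0 °C → rt
Reagents that add atoms: none
Why: Buffered Dess–Martin oxidation gives the aldehyde (ring C14) without acid that could open the epoxide; the tertiary oxygen is silylated, so no lactol can form.

Step 23
Reactants: 34 (4S)-4-[(2R,4R,5S)-4-{2-[(2S,3S)-3-(but-3-yn-1-yl)-2-methyloxiran-2-yl]ethyl}-5-methyl-6-oxooxan-2-yl]-4-(triethylsilyloxy)pentanal
Product: 35 macrocyclic bis(triethylsilyl) ether: 14-membered ring with C1 methylene and C14–OSiEt3 (both C14 epimers) and (4S,5S)-epoxide and C8/C10 lactone and C11–OSiEt3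
Conditions: Ni(cod)2 (30 mol%), 1,3-bis(2,6-diisopropylphenyl)-4,5-diphenyl-4,5-dihydroimidazolium tetrafluoroborate (30 mol%), KOtBu (30 mol%), Et3SiH (5 equiv), THF, rt, syringe-pump addition of 34 (final 0.003 M)
Reagents that add atoms: triethylsilane, CC[SiH](CC)CC
Why: Nickel-catalysed reductive alkyne–aldehyde macrocyclisation; zerovalent nickel couples alkyne and aldehyde to an oxanickelacycle that the silane cleaves, and the very bulky N-heterocyclic carbene directs the aldehyde carbon to the internal alkyne carbon, so the ring closes in the exo sense to the 14-membered exocyclic alkene and not to the 15-membered E-alkene. The C14 configuration is not relied on and both epimers are carried on.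

Step 24
Reactants: 35 macrocyclic bis(triethylsilyl) ether (both C14 epimers)
Product: 36 macrocyclic allylic alcohols: as 35 with C14–OH (both C14 epimers) and C11–OSiEt3 kept
Conditions: HF·pyridine, pyridine, THF, 0 °C
Reagents that add atoms: none
Why: The secondary allylic triethylsilyl ether is cleaved much faster than the hindered tertiary one, and pyridine buffering protects the trisubstituted epoxide (selective desilylation).

Step 25
Reactants: 36 macrocyclic allylic alcohols (both C14 epimers)
Product: 37 macrocyclic α-methylene ketone: as 36 with C14=O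
Conditions: DMP, NaHCO3, CH2Cl2, 0 °C
Reagents that add atoms: none
Why: Dess–Martin oxidation converges both epimers on one enone and clears the uncontrolled C14 centre; the cross-conjugated enone is used at once to avoid dimerisation.

Step 26
Reactants: 37 macrocyclic α-methylene ketone
Product: 38 (14S)-macrocyclic allylic alcohol: as 36 with C14–OH of S configuration
Conditions: (R)-2-methyl-CBS-oxazaborolidine [(R)-1-methyl-3,3-diphenyltetrahydro-1H,3H-pyrrolo[1,2-c][1,3,2]oxazaborole] (1.0 equiv), catecholborane, toluene, −78 °C
Reagents that add atoms: none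
Why: Corey–Bakshi–Shibata 1,2-reduction of an enone with catecholborane; the 1,1-disubstituted alkenyl carbon C1 acts as the large group and C13H2 as the small one, so the (R)-catalyst should give the (14S) alcohol, the epimer needed for an invertive displacement; catecholborane at low temperature does not hydroborate the alkene or reduce the lactone.

Step 27
Reactants: 39 2,3-dimethylbut-2-ene
Product: 40 2-hydroperoxy-2-methoxypropane
Conditions: O3, CH2Cl2–MeOH (4:1), −78 °C; N2 purge, used as a dried solution
Reagents that add atoms: ozone, [O-][O+]=O; methanol, CO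
Why: Ozonolysis in methanol; the carbonyl oxide from the symmetric alkene is trapped by the solvent to give the α-methoxy hydroperoxide, a monoprotected form of hydrogen peroxide whose ketal is cleaved by mild acid.

Step 28
Reactants: 38 (14S)-macrocyclic allylic alcohol, 40 2-hydroperoxy-2-methoxypropane
Product: 43 (14R)-macrocyclic peroxy ketal: C14–OO–C(CH3)2OCH3 with C11–OSiEt3, via mesylate 41 (not isolated), via potassium peroxide 42 (not isolated)
Conditions: 38, Ms2O, Et3N, CH2Cl2, −40 °C; transferred cold into 40 (4 equiv), KOtBu (3.5 equiv), 18-crown-6, DMF, −40 → 0 °C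
Reagents that add atoms: none
Why: Mesylation retains the C14 configuration, and the peroxide anion displaces the allylic mesylate by SN2 with inversion to give the (14R) peroxide (alkylation of a hydroperoxide anion with a sulfonate). The tertiary perketal anion is a strong α-nucleophile but a weak base and a poor acyl acceptor partner, which should spare the lactone, and the silyl group on the C11 oxygen keeps that oxygen from closing a tetrahydrofuran.

Step 29
Reactants: 43 (14R)-macrocyclic peroxy ketal
Product: 44 target hydroperoxide CNP0319766.1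
Conditions: HF·pyridine, pyridine, THF, 0 °C → rt; then AcOH–THF–H2O, rt
Reagents that add atoms: none
Why: Buffered fluoride removes the tertiary triethylsilyl ether and dilute aqueous acid hydrolyses the peroxy ketal to the free hydroperoxide (silyl ether cleavage and ketal hydrolysis); both operations are mild enough that the trisubstituted epoxide and the O–O bond should survive.

## Compound list

1 | (S)-linalool, (3S)-3,7-dimethylocta-1,6-dien-3-ol | C=C[C@@](C)(O)CCC=C(C)C | starting material
2 | (S)-linalool triethylsilyl ether | C=C[C@@](C)(O[Si](CC)(CC)CC)CCC=C(C)C | intermediate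
3 | ozonide (1,2,4-trioxolane) of the 6,7-alkene of 2 | C=C[C@@](C)(O[Si](CC)(CC)CC)CCC1OOC(C)(C)O1 | intermediate
4 | (4S)-4-methyl-4-(triethylsilyloxy)hex-5-en-1-ol | C=C[C@@](C)(O[Si](CC)(CC)CC)CCCO | intermediate
5 | (4S)-1-(4-methoxybenzyloxy)-4-methyl-4-(triethylsilyloxy)hex-5-ene | C=C[C@@](C)(O[Si](CC)(CC)CC)CCCOCc1ccc(OC)cc1 | intermediate
6 | (2S)-5-(4-methoxybenzyloxy)-2-methyl-2-(triethylsilyloxy)pentanal | O=C[C@@](C)(O[Si](CC)(CC)CC)CCCOCc1ccc(OC)cc1 | intermediate
7 | tert-butyl(but-3-yn-1-yloxy)dimethylsilane | C#CCCO[Si](C)(C)C(C)(C)C | starting material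
8 | (E)-[4-(tert-butyldimethylsilyloxy)but-1-en-1-yl]zirconocene chloride | Cl[Zr](/C=C/CCO[Si](C)(C)C(C)(C)C)(C1C=CC=C1)C1C=CC=C1 | intermediate
9 | (E)-[4-(tert-butyldimethylsilyloxy)but-1-en-1-yl](methyl)zinc | C[Zn]/C=C/CCO[Si](C)(C)C(C)(C)C | intermediate
10 | (3E,6S)-1-(tert-butyldimethylsilyloxy)-9-(4-methoxybenzyloxy)-6-methyl-6-(triethylsilyloxy)non-3-en-5-ol, both C5 epimers | OC(/C=C/CCO[Si](C)(C)C(C)(C)C)[C@@](C)(O[Si](CC)(CC)CC)CCCOCc1ccc(OC)cc1 | intermediate
11 | (3E,6S)-1-(tert-butyldimethylsilyloxy)-9-(4-methoxybenzyloxy)-6-methyl-6-(triethylsilyloxy)non-3-en-5-one | O=C(/C=C/CCO[Si](C)(C)C(C)(C)C)[C@@](C)(O[Si](CC)(CC)CC)CCCOCc1ccc(OC)cc1 | intermediate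
12 | ethynyltriisopropylsilane | C#C[Si](C(C)C)(C(C)C)C(C)C | starting material
13 | (3R,6S)-1-(tert-butyldimethylsilyloxy)-9-(4-methoxybenzyloxy)-6-methyl-6-(triethylsilyloxy)-3-[(triisopropylsilyl)ethynyl]nonan-5-one | CC(C)[Si](C#C[C@H](CCO[Si](C)(C)C(C)(C)C)CC(=O)[C@@](C)(O[Si](CC)(CC)CC)CCCOCc1ccc(OC)cc1)(C(C)C)C(C)C | intermediate
14 | (3R,5R,6S)-1-(tert-butyldimethylsilyloxy)-9-(4-methoxybenzyloxy)-6-methyl-6-(triethylsilyloxy)-3-[(triisopropylsilyl)ethynyl]nonan-5-ol | CC(C)[Si](C#C[C@H](CCO[Si](C)(C)C(C)(C)C)C[C@@H](O)[C@@](C)(O[Si](CC)(CC)CC)CCCOCc1ccc(OC)cc1)(C(C)C)C(C)C | intermediate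
15 | silver acetylide of 16 | [Ag]C#C[C@H](CCO[Si](C)(C)C(C)(C)C)C[C@@H](O)[C@@](C)(O[Si](CC)(CC)CC)CCCOCc1ccc(OC)cc1 | intermediate
16 | (3R,5R,6S)-1-(tert-butyldimethylsilyloxy)-3-ethynyl-9-(4-methoxybenzyloxy)-6-methyl-6-(triethylsilyloxy)nonan-5-ol | C#C[C@H](CCO[Si](C)(C)C(C)(C)C)C[C@@H](O)[C@@](C)(O[Si](CC)(CC)CC)CCCOCc1ccc(OC)cc1 | intermediate
17 | (4R,6R)-4-[2-(tert-butyldimethylsilyloxy)ethyl]-6-[(2S)-5-(4-methoxybenzyloxy)-2-(triethylsilyloxy)pentan-2-yl]-3-methylideneoxan-2-one | CC(C)(C)[Si](C)(C)OCC[C@@H]1C[C@@H](OC(=O)C1=C)[C@@](C)(O[Si](CC)(CC)CC)CCCOCc1ccc(OC)cc1 | intermediate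
18 | (3R,4R,6R)-3-methyl lactone, the 3,4-cis epimer of 19 | CC(C)(C)[Si](C)(C)OCC[C@@H]1C[C@@H](OC(=O)[C@@H]1C)[C@@](C)(O[Si](CC)(CC)CC)CCCOCc1ccc(OC)cc1 | intermediate
19 | (3S,4R,6R)-4-[2-(tert-butyldimethylsilyloxy)ethyl]-3-methyl-6-[(2S)-5-(4-methoxybenzyloxy)-2-(triethylsilyloxy)pentan-2-yl]oxan-2-one | CC(C)(C)[Si](C)(C)OCC[C@@H]1C[C@@H](OC(=O)[C@H]1C)[C@@](C)(O[Si](CC)(CC)CC)CCCOCc1ccc(OC)cc1 | intermediate
20 | (3S,4R,6R)-4-(2-hydroxyethyl)-3-methyl-6-[(2S)-5-(4-methoxybenzyloxy)-2-(triethylsilyloxy)pentan-2-yl]oxan-2-one | OCC[C@@H]1C[C@@H](OC(=O)[C@H]1C)[C@@](C)(O[Si](CC)(CC)CC)CCCOCc1ccc(OC)cc1 | intermediate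
21 | (3S,4S,6R)-4-(2-iodoethyl)-3-methyl-6-[(2S)-5-(4-methoxybenzyloxy)-2-(triethylsilyloxy)pentan-2-yl]oxan-2-one | ICC[C@@H]1C[C@@H](OC(=O)[C@H]1C)[C@@](C)(O[Si](CC)(CC)CC)CCCOCc1ccc(OC)cc1 | intermediate
22 | hex-4-yn-1-ol | CC#CCCCO | starting material
23 | alkenylzirconocene from 22 (zirconium on C5 and on oxygen) | C/C(=C\CCCO[Zr](Cl)(C1C=CC=C1)C1C=CC=C1)[Zr](Cl)(C1C=CC=C1)C1C=CC=C1 | intermediate
24 | (E)-5-iodohex-4-en-1-ol | C/C(I)=C\CCCO | intermediate
25 | (E)-5-iodohex-4-enal | C/C(I)=C\CCC=O | intermediate
26 | (E)-6-iodohept-5-en-1-yne | C/C(I)=C\CCC#C | intermediate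
27 | lithium acetylide of 26 | [Li]C#CCC/C=C(\C)I | intermediate
28 | (E)-(6-iodohept-5-en-1-yn-1-yl)trimethylsilane | C/C(I)=C\CCC#C[Si](C)(C)C | intermediate
29 | alkylzinc iodide from 21 | I[Zn]CC[C@@H]1C[C@@H](OC(=O)[C@H]1C)[C@@](C)(O[Si](CC)(CC)CC)CCCOCc1ccc(OC)cc1 | intermediate
30 | (3S,4R,6R)-3-methyl-4-[(3E)-3-methyl-8-(trimethylsilyl)oct-3-en-7-yn-1-yl]-6-[(2S)-5-(4-methoxybenzyloxy)-2-(triethylsilyloxy)pentan-2-yl]oxan-2-one | C[Si](C)(C)C#CCC/C=C(\C)CC[C@@H]1C[C@@H](OC(=O)[C@H]1C)[C@@](C)(O[Si](CC)(CC)CC)CCCOCc1ccc(OC)cc1 | intermediate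
31 | (3S,4R,6R)-3-methyl-4-[(3E)-3-methyloct-3-en-7-yn-1-yl]-6-[(2S)-5-(4-methoxybenzyloxy)-2-(triethylsilyloxy)pentan-2-yl]oxan-2-one | C#CCC/C=C(\C)CC[C@@H]1C[C@@H](OC(=O)[C@H]1C)[C@@](C)(O[Si](CC)(CC)CC)CCCOCc1ccc(OC)cc1 | intermediate
32 | (3S,4R,6R)-4-{2-[(2S,3S)-3-(but-3-yn-1-yl)-2-methyloxiran-2-yl]ethyl}-3-methyl-6-[(2S)-5-(4-methoxybenzyloxy)-2-(triethylsilyloxy)pentan-2-yl]oxan-2-one | C#CCC[C@@H]1O[C@@]1(C)CC[C@@H]1C[C@@H](OC(=O)[C@H]1C)[C@@](C)(O[Si](CC)(CC)CC)CCCOCc1ccc(OC)cc1 | intermediate
33 | (3S,4R,6R)-4-{2-[(2S,3S)-3-(but-3-yn-1-yl)-2-methyloxiran-2-yl]ethyl}-6-[(2S)-5-hydroxy-2-(triethylsilyloxy)pentan-2-yl]-3-methyloxan-2-one | C#CCC[C@@H]1O[C@@]1(C)CC[C@@H]1C[C@@H](OC(=O)[C@H]1C)[C@@](C)(O[Si](CC)(CC)CC)CCCO | intermediate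
34 | (4S)-4-[(2R,4R,5S)-4-{2-[(2S,3S)-3-(but-3-yn-1-yl)-2-methyloxiran-2-yl]ethyl}-5-methyl-6-oxooxan-2-yl]-4-(triethylsilyloxy)pentanal | C#CCC[C@@H]1O[C@@]1(C)CC[C@@H]1C[C@@H](OC(=O)[C@H]1C)[C@@](C)(O[Si](CC)(CC)CC)CCC=O | intermediate
35 | macrocyclic bis(triethylsilyl) ether: 14-membered ring, C1 methylene, C14–OSiEt3 (both epimers), (4S,5S)-epoxide, C8/C10 lactone, C11–OSiEt3 | C=C1CC[C@@H]2O[C@@]2(C)CC[C@@H]2C[C@@H](OC(=O)[C@H]2C)[C@@](C)(O[Si](CC)(CC)CC)CCC1O[Si](CC)(CC)CC | intermediate
36 | macrocyclic allylic alcohols: as 35 with C14–OH (both epimers) | C=C1CC[C@@H]2O[C@@]2(C)CC[C@@H]2C[C@@H](OC(=O)[C@H]2C)[C@@](C)(O[Si](CC)(CC)CC)CCC1O | intermediate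
37 | macrocyclic α-methylene ketone: as 36 with C14=O | C=C1CC[C@@H]2O[C@@]2(C)CC[C@@H]2C[C@@H](OC(=O)[C@H]2C)[C@@](C)(O[Si](CC)(CC)CC)CCC1=O | intermediate
38 | (14S)-macrocyclic allylic alcohol | C=C1CC[C@@H]2O[C@@]2(C)CC[C@@H]2C[C@@H](OC(=O)[C@H]2C)[C@@](C)(O[Si](CC)(CC)CC)CC[C@@H]1O | intermediate
39 | 2,3-dimethylbut-2-ene | CC(C)=C(C)C | starting material
40 | 2-hydroperoxy-2-methoxypropane | COC(C)(C)OO | intermediate
41 | (14S)-macrocyclic allylic mesylate | C=C1CC[C@@H]2O[C@@]2(C)CC[C@@H]2C[C@@H](OC(=O)[C@H]2C)[C@@](C)(O[Si](CC)(CC)CC)CC[C@@H]1OS(C)(=O)=O | intermediate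
42 | potassium 2-methoxypropan-2-yl peroxide | [K+].COC(C)(C)O[O-] | intermediate
43 | (14R)-macrocyclic peroxy ketal, C11–OSiEt3 | C=C1CC[C@@H]2O[C@@]2(C)CC[C@@H]2C[C@@H](OC(=O)[C@H]2C)[C@@](C)(O[Si](CC)(CC)CC)CC[C@H]1OOC(C)(C)OC | intermediate
44 | CNP0319766.1: (4S,5S,8R,10R,11S,14R)-macrocycle with (3S)-methyl lactone, C11–OH and C14–OOH | C=C1CC[C@@H]2O[C@@]2(C)CC[C@@H]2C[C@@H](OC(=O)[C@H]2C)[C@@](C)(O)CC[C@H]1OO | target

## Step count and least certain steps

Total step count: 29. Longest linear sequence: 24 steps (steps 1–13, 18–26, 28 and 29); steps 14–17 and step 27 are side branches.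

**Step 10 (key step).** Three things may go wrong. Palladium hydride may insert in the linear sense at this α-branched alkyne. Intramolecular capture of the acylpalladium species by a hindered secondary hydroxyl may be slow, so that alkyne oligomerisation and catalyst decay win. The acid co-catalyst may strip a silyl or PMB ether. The fallback sets out from 16 and avoids carbonylation altogether. The alkyne is hydroborated in the anti-Markovnikov sense with dicyclohexylborane and oxidised with NaBO3, and the resulting aldehyde closes onto the C5 hydroxyl as the six-membered lactol F1. Oxidation of the lactol with catalytic 2,2,6,6-tetramethylpiperidin-1-oxyl and PhI(OAc)2 gives the 3-unsubstituted lactone F2. Deprotonation with LiN(iPr)2 at −78 °C and methylation with iodomethane should occur anti to the C4 arm and give the trans-3-methyl lactone directly. This fallback comes back to the route at 19.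

**Step 28.** The peroxide anion may attack the methylene terminus (SN2′), the allylic mesylate may ionise with loss of configuration or undergo elimination to a diene, the C11 silyl ether oxygen may participate, or the anion may add to the lactone. The fallback sets out from 36 (either C14 epimer) and changes from substitution to an ene reaction. Mitsunobu activation with 2-nitrobenzenesulfonylhydrazide, PPh3 and diethyl azodicarboxylate gives an allylic diazene that loses dinitrogen with 1,3-transposition to the macrocyclic E-trisubstituted alkene F3 (C14=C1 with a methyl group on C1). Photooxygenation (O2, visible light, tetraphenylporphyrin, CH2Cl2, −20 °C) then effects a Schenck ene reaction in which hydrogen is taken from the methyl group, returning the exocyclic methylene and placing OOH on C14 in the silyl-protected hydroperoxide F4. HF·pyridine removes the silyl group, and the fallback comes back to the route at 44. Regiochemistry and the C14 face are then governed by the ring and not by a reagent, so this is the weaker option in stereocontrol.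

**Step 23.** The closure may take the endo course to the 15-membered ring, oligomerise at practical dilution, or be diverted by nickel insertion into the homopropargylic epoxide or by alkyne trimerisation. The fallback sets out from 33 and uses a Nozaki–Hiyama–Kishi closure. Me3SnCu·SMe2 with methanol adds to the terminal alkyne to give the 2-stannyl-1-alkene F5. Iodine converts this into the 2-iodo-1-alkene F6, and Dess–Martin oxidation gives the iodo aldehyde F7. CrCl2 with catalytic NiCl2 in DMSO–THF at high dilution closes the same C1–C14 bond and gives the free allylic alcohols, so the fallback comes back to the route at 36.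

**Step 7.** The bulky α′-quaternary ketone may slow insertion so that alkyne dimerisation dominates, or catalyst control may be eroded. The fallback sets out from 11 and introduces the two carbons as a vinyl group. A Hayashi–Miyaura addition of potassium vinyltrifluoroborate with Rh(acac)(C2H4)2 and (S)-BINAP gives the β-vinyl ketone F8 with the same facial sense. Reduction with the (S)-oxazaborolidine and catecholborane gives the homoallylic alcohol F9. Lemieux–Johnson cleavage (catalytic OsO4, NaIO4) of the vinyl group gives an aldehyde that is trapped as the five-membered lactol F10. Ohira–Bestmann homologation of the lactol gives the ethynyl carbinol, and the fallback comes back to the route at 16.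

## Further compounds

F1 | step 10 | six-membered lactol from anti-Markovnikov hydration of 16 | CC(C)(C)[Si](C)(C)OCC[C@@H]1C[C@@H](OC(O)C1)[C@@](C)(O[Si](CC)(CC)CC)CCCOCc1ccc(OC)cc1
F2 | step 10 | (4R,6R)-3-unsubstituted lactone | CC(C)(C)[Si](C)(C)OCC[C@@H]1C[C@@H](OC(=O)C1)[C@@](C)(O[Si](CC)(CC)CC)CCCOCc1ccc(OC)cc1
F3 | step 28 | macrocyclic E-trisubstituted alkene (C14=C1, methyl on C1), C11–OSiEt3 | C1/C=C(\C)CC[C@@H]2O[C@@]2(C)CC[C@@H]2C[C@@H](OC(=O)[C@H]2C)[C@@](C)(O[Si](CC)(CC)CC)C1
F4 | step 28 | (14R)-hydroperoxide with C11–OSiEt3 | C=C1CC[C@@H]2O[C@@]2(C)CC[C@@H]2C[C@@H](OC(=O)[C@H]2C)[C@@](C)(O[Si](CC)(CC)CC)CC[C@H]1OO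
F5 | step 23 | 2-(trimethylstannyl)-1-alkene alcohol from 33 | C=C([Sn](C)(C)C)CC[C@@H]1O[C@@]1(C)CC[C@@H]1C[C@@H](OC(=O)[C@H]1C)[C@@](C)(O[Si](CC)(CC)CC)CCCO
F6 | step 23 | 2-iodo-1-alkene alcohol | C=C(I)CC[C@@H]1O[C@@]1(C)CC[C@@H]1C[C@@H](OC(=O)[C@H]1C)[C@@](C)(O[Si](CC)(CC)CC)CCCO
F7 | step 23 | 2-iodo-1-alkene aldehyde | C=C(I)CC[C@@H]1O[C@@]1(C)CC[C@@H]1C[C@@H](OC(=O)[C@H]1C)[C@@](C)(O[Si](CC)(CC)CC)CCC=O
F8 | step 7 | (3R,6S)-β-vinyl ketone | C=C[C@H](CCO[Si](C)(C)C(C)(C)C)CC(=O)[C@@](C)(O[Si](CC)(CC)CC)CCCOCc1ccc(OC)cc1
F9 | step 7 | (3R,5R,6S)-homoallylic alcohol | C=C[C@H](CCO[Si](C)(C)C(C)(C)C)C[C@@H](O)[C@@](C)(O[Si](CC)(CC)CC)CCCOCc1ccc(OC)cc1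
F10 | step 7 | five-membered lactol from cleavage of F9 | OC1[C@H](CCO[Si](C)(C)C(C)(C)C)C[C@@H](O1)[C@@](C)(O[Si](CC)(CC)CC)CCCOCc1ccc(OC)cc1
A1 | alternative 1 | 14-membered diene acid with silyl-protected allylic alcohol | C=C1CC/C=C(\C)CC[C@H](C/C=C(\C)CC[C@@H]1O[Si](C)(C)C(C)(C)C)[C@H](C)C(=O)O
A2 | alternative 1 | epoxy hydroxy lactone with silyl-protected allylic alcohol | C=C1CC[C@@H]2O[C@@]2(C)CC[C@@H]2C[C@@H](OC(=O)[C@H]2C)[C@@](C)(O)CC[C@@H]1O[Si](C)(C)C(C)(C)C
A3 | alternative 2 | acyclic allylic carbonate with terminal allylic phenyl sulfone | O=S(=O)(c1ccccc1)C/C=C(\C)CC[C@@H]1C[C@@H](OC(=O)[C@H]1C)[C@@](C)(O[Si](CC)(CC)CC)CC[C@H](O[Si](C)(C)C(C)(C)C)C(=C)COC(=O)OC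
A4 | alternative 2 | macrocyclic sulfone (sulfone-bearing carbon unassigned) | C=C1CC(S(=O)(=O)c2ccccc2)/C=C(\C)CC[C@@H]2C[C@@H](OC(=O)[C@H]2C)[C@@](C)(O[Si](CC)(CC)CC)CC[C@@H]1O[Si](C)(C)C(C)(C)C
A5 | alternative 3 | primary iodide with 5,6-dihydropyran-2-one acceptor | C=C(CC[C@@H]1O[C@@]1(C)CCI)[C@@H](O[Si](C)(C)C(C)(C)C)CC[C@](C)(O[Si](CC)(CC)CC)[C@H]1CC=CC(=O)O1
A6 | alternative 3 | macrocyclic epoxy lactone lacking the C3 methyl | C=C1CC[C@@H]2O[C@@]2(C)CC[C@@H]2C[C@@H](OC(=O)C2)[C@@](C)(O[Si](CC)(CC)CC)CC[C@@H]1O[Si](C)(C)C(C)(C)C
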